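Before any Sbt goes into the beta run, decide what it will be judged by: the Pdt it holds at 36 min. It has the charge of the theta run, so that run is its early history.

| flask | Sbt | Ptn | Ctl | Pdt | time |
|---|---|---|---|---|---|
| theta | 0.600 M | 0.720 M | 0.00120 M |  |  |
| gamma | 0.600 M | 0.720 M | 0.00360 M |  |  |
| delta | 0.600 M | 0.720 M | 0.00120 M | 0.180 M |  |
| zeta | 0.600 M | 0.360 M | 0.00120 M |  |  |
| beta | 0.600 M | 0.720 M | 0.00120 M |  | 36 min |

| run | time / min | [Pdt] / M |
|---|---|---|
| theta run | 0.48 | 0.0466 |
| theta run | 1.1 | 0.1125 |
| theta run | 2.4 | 0.2184 |
| theta run | 5.4 | 0.3903 |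
| theta run | 12 | 0.5264 |
| gamma run | 0.48 | 0.1410 |
| gamma run | 1.1 | 0.2857 |
| gamma run | 2.4 | 0.4641 |
| gamma run | 5.4 | 0.5724 |
| gamma run | 12 | 0.5845 |
| delta run | 0.48 | 0.2263 |
| delta run | 1.1 | 0.2881 |
| delta run | 2.4 | 0.3967 |
| delta run | 5.4 | 0.5723 |
| delta run | 12 | 0.7053 |
| zeta run | 0.48 | 0.0491 |
| zeta run | 1.1 | 0.1010 |
| zeta run | 2.4 | 0.2009 |
| zeta run | 5.4 | 0.3380 |
| zeta run | 12 | 0.3597 |

(standard deviation of a reading: 0.002 M)

- Overall: Sbt + Ptn -> Pdt, with Ctl as catalyst.
- Constant volume, constant temperature.
- What is held in complexes is read along with the free species.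
- "The second partner" is Ptn.
- An order is taken over about fifteen percent of the charge, up and down.

- order of the initial rate in [Ctl], near the charge of the theta run, the rate being that where two percent of its Sbt are Pdt
- order of the initial rate in [Ptn], near the charge of the theta run, the rate being that where two percent of its Sbt are Pdt
- Pdt in the beta run at 36 min, as a share of the Sbt charged

Does Ctl set the pace? With 3.00 times the Ctl of the theta run, the gamma run reads 3.03 times its Pdt at 0.48 min, so I put the order in Ctl near one.

Does Ptn set it? The zeta run has half the Ptn of the theta run, yet at 1.1 min it reads 0.1010 M against 0.1125 M, so I put that order well below one.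

Then why compute the whole yield? I would compute the small part that is missing. In the gamma run Ptn, at 0.720 M, is more than the 0.600 M of Sbt, which makes Sbt the limiting reagent, yet Pdt has slowed to 0.5845 M at 12 min. That leaves 2.58 % of the Sbt charged unaccounted for.

Is Pdt holding itself back? The delta run has made 0.5253 M at 12 min beyond what it was given, against 0.5264 M in the theta run, so added Pdt shows no effect on these readings.

Where is the weak spot? It is my assumption that Sbt is lost at a pace of its own while Pdt keeps pace with Ctl. If so, the missing share goes as one over Ctl. Scaled to the Ctl of the theta run, the leak, the share of the Sbt charged that never becomes Pdt, is 7.75 %. That puts the ceiling at 0.554 M.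

Will the beta run reach that ceiling in time? In the theta run the gap to the ceiling shrank 6.02 times in 6.60 min, and the beta run has 24.0 min more. I therefore commit to 92.2 %.

The forecast gives orders of 1 in Ctl and 0.09 in Ptn, and 95 % for the beta run, higher than my figure. Its ground is that “beta should approach gamma's plateau, perhaps slightly below it”.

The flask gives 92.1 %, with orders of 1.0 in Ctl and 0.079 in Ptn, and the forecast stands within its margins.

    Ctl + Sbt → L + Lvg (238.8 L mol⁻¹ min⁻¹)
    L + Ptn → Pdt + Ctl (1638 L mol⁻¹ min⁻¹)
    Sbt → G (0.01866 min⁻¹)
    Ctl + Sbt ⇌ Ctl.Sbt, settled at all times (0.7570 L mol⁻¹)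

The forecast would be wrong if a run at this Ctl showed a leak beyond the margin around its 5.00 %. A fit of the main steps leaves residuals of 3.8 times the scatter, and in the scheme the step from Sbt to G lies beside those steps. The delta run has the Sbt, Ptn and Ctl of the theta run, so the leak puts its ceiling, with the Pdt it was given, at 0.734 M, and the delta run reads 0.7053 M at 12 min, less than that ceiling.

The earlier runs and the new flask stem from a simulated flask on assumed constants.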